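The constants I wanted for this substrate were hidden in the winter and midnight runs, and I wanted them for a row of five charges of coupling partner, read at the same hour.

| flask | substrate | coupling partner | remark | time |
|---|---|---|---|---|
| winter | 20 mM | 15 mM | run made earlier |  |
| midnight | 20 mM | 250 mM | run made earlier |  |
| Saturday's | 20 mM | 20.0 mM |  | 80 min |
| Wednesday's | 20 mM | 40.0 mM |  | 80 min |
| Monday's | 20 mM | 80.0 mM |  | 80 min |
| Friday's | 20 mM | 150 mM |  | 80 min |
| Thursday's | 20 mM | 300 mM |  | 80 min |

| run | time / min | target / % | substrate / % |
|---|---|---|---|
| winter | 5.00 | 0.3 | 75.1 |
| winter | 6.00 | 0.1 | 69.3 |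
| winter | 10.0 | 3.4 | 56.0 |
| winter | 15.0 | 4.0 | 41.3 |
| winter | 25.0 | 8.6 | 25.2 |
| winter | 40.0 | 10.2 | 14.1 |
| winter | 60.0 | 14.7 | 9.2 |
| midnight | 3.00 | 2.2 | 51.7 |
| midnight | 8.00 | 11.2 | 18.4 |
| midnight | 15.0 | 15.7 | 5.2 |
| midnight | 25.0 | 17.6 | 0.5 |
| midnight | 30.0 | 19.8 | 0.8 |
| midnight | 40.0 | 18.2 | 0 |
| midnight | 60.0 | 17.8 | 0 |

(readings scatter by 1 percentage point)

- percentages count the substrate that a species holds: one side product counts as two
- the numbers in the tables scatter with a standard deviation of 1 percentage point
- steps under discussion: substrate <-> tautomer; substrate + coupling partner -> isomer of the product; coupling partner + tautomer -> target; substrate + tautomer -> side product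
- "hardly changes" means that all values lie within two and a half points (for a concentration: within two and a half percent of the largest)

- [target] at the end for Saturday's, Wednesday's, Monday's, Friday's, Thursday's, in this order
- how that number moves from the first to the last of them (hardly changes / falls all the way / rises all the way / rises, then falls / falls, then rises)

I turned the question round and asked what the given numbers must look like for the row not to peak. Substrate has three exits: on its own into the tautomer, which the partner then captures as target, with the partner into the isomer of the product, and with the tautomer into the side product, and I set the third aside in this reckoning so as to weigh the first two against each other. So I took its decay constant to climb in a straight line with the partner charge, a fair pseudo-first-order picture for the midnight run, where the 250 mM of partner stands in excess over the 20 mM of substrate, but only a rough one for the winter run, where the 15 mM of partner stands below the 20 mM of substrate. The winter reading of 25.2% substrate after 25.0 min gave 0.0551 min⁻¹, and the midnight reading of 18.4% after 8.00 min gave 0.212 min⁻¹. That line put at 67.8 mM the partner concentration at which substrate leaves as fast for the isomer as for the tautomer, which I called the balance charge. A row that kept rising asked, I reasoned, for a balance charge above Thursday's 300 mM, and a row that kept falling for one below Saturday's 20.0 mM. This one lay 4.42 times under the first and 3.39 times over the second, so I committed to a rise and then a fall. With the side product set aside, I estimated the isomer's share of the substrate as the charge over the charge plus the balance charge, which for Thursday's flask made 81.6%, and that left an estimated ceiling of 3.69 mM for target.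

The forecast gave 4.4 mM, 5.3 mM, 6 mM, 5 mM and 3.3 mM, shape rises, then falls, on the ground that “The optimum should lie near 80 mM”.

The flasks gave 4.19 mM, 6.01 mM, 6.34 mM, 5.12 mM and 3.38 mM, shape rises, then falls.

    substrate ⇌ tautomer (K = 1.50, k = 7.70 × 10⁻⁴ s⁻¹)
    substrate + coupling partner → isomer of the product (k = 0.0110 M⁻¹ s⁻¹)
    coupling partner + tautomer → target (k = 0.0200 M⁻¹ s⁻¹)
    substrate + tautomer → side product (k = 0.0620 M⁻¹ s⁻¹)

Thursday's flask held 80.9% isomer against my 81.6%, and its target of 3.38 mM stood under my ceiling of 3.69 mM; the row turned at 63 mM, with the balance charge at 67.8 mM. The same share for Friday's flask comes to 68.9%, and Friday's flask holds 67.9% isomer. At the low end, Saturday's target was held down by the step from substrate and tautomer to side product together with the hour of the reading: from 4.19 mM it goes to 6.71 mM without that step, and to 5.80 mM when read ten times later.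

All runs are calculated with constants of no real substance, noise included.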